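## Retrosynthetic overview

1. The lactol ring is made last: target ⇐ δ-hydroxy ketone ⇐ tertiary C6 radical (from a C6 spiro-epoxide of the bridged ketone) + ethyl vinyl ketone.
2. Seven-membered ring D ⇐ intramolecular 1,8-addition of the C9 ketone enolate to a vinyl group that is cross-coupled onto a dienyl triflate at C12.
3. Ring E and the quaternary C17 ⇐ enantioselective Pd-catalysed intramolecular α-alkenylation (C17–C13) of a piperidone that carries a 2-bromo-enone.
4. That precursor ⇐ ester enolate of a piperidone propanoate + 2-bromo-3-ethoxycyclopentenone (Stork–Danheiser union); the pieces come from 1-methylpiperidin-4-one/methyl acrylate and cyclopentane-1,3-dione.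
5. Ring order: the piperidine and ring F arrive with the starting materials, then ring E, ring D, and the lactol ring.

## Labels and assumptions

- Atom labels follow the target SMILES from left to right: C1 (CH3), C2, C3 (hemiketal C), C4, C5, C6 (spiro C), C7 (OCH2), O8, C9 (bridgehead CH), C10, C11, C12, C13, C14, C15 (C–CO2Me), C16, C17 (quaternary bridgehead), C18 (NCH2), N, C19 (NCH2), C20, C21. Target = (3R,6R,9S,17R). Ring F = C12/C13/C14/C20/C21, ring E = C13–C17, ring D = the seven-membered ring.
- Assumption: C3 equilibrates through the open hydroxy ketone, and the 3R anomer is the thermodynamic one (hydroxyl axial, ethyl and C17 equatorial on the tetrahydropyran chair).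
- Assumption: (R)-DTBM-SEGPHOS is written as the ligand antipode that gives the 17S spiro centre in step 8; if the first run shows the opposite sense, the (S)-ligand is used and nothing else changes.
- CIP descriptors at C9 and C17 change between the ketone stage (9R,17S) and the target (9S,17R) only because substituent priorities change; the geometry is the same.

## Route

**Step 1**
Reactants: 1 cyclopentane-1,3-dione
Product: 2 3-ethoxycyclopent-2-en-1-one
Conditions: EtOH, TsOH (cat.), toluene, reflux (Dean–Stark)
Reagents that add atoms: ethanol, CCO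
Why: Acid-catalysed enol etherification of the fully enolised 1,3-dione with azeotropic removal of water gives the vinylogous ester (no stereocentre).

**Step 2**
Reactants: 2 3-ethoxycyclopent-2-en-1-one
Product: 3 2-bromo-3-ethoxycyclopent-2-en-1-one
Conditions: NBS, CH2Cl2, 0 °C
Reagents that add atoms: N-bromosuccinimide, O=C1CCC(=O)N1Br
Why: Electrophilic α-bromination of the electron-rich vinylogous ester by NBS occurs only at C-2, giving the vinyl bromide needed for step 8.

**Step 3**
Reactants: 4 1-methylpiperidin-4-one; 5 methyl acrylate
Product: 7 methyl 3-(1-methyl-4-oxopiperidin-3-yl)propanoate (racemic), via pyrrolidine enamine 6 (not isolated)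
Conditions: pyrrolidine, TsOH (cat.), toluene, reflux (Dean–Stark); 5, MeCN, reflux; then AcOH, NaOAc, H2O, rt
Reagents that add atoms: water, O
Why: Stork enamine Michael addition, in which the pyrrolidine enamine adds once to the acrylate and hydrolysis returns the ketone; the new centre (C17) is racemic and is planarised again in step 8.

**Step 4**
Reactants: 7 methyl 3-(1-methyl-4-oxopiperidin-3-yl)propanoate
Product: 8 methyl 3-(4,4-dimethoxy-1-methylpiperidin-3-yl)propanoate (racemic)
Conditions: HC(OMe)3, MeOH, TsOH·H2O (1.2 equiv), reflux; NaHCO3 (aq.)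
Reagents that add atoms: trimethyl orthoformate, COC(OC)OC; methanol, CO
Why: Ketalisation driven by the orthoformate masks the ketone so that step 7 enolises only the ester, with a full equivalent of acid because the amine takes up the first.

**Step 5**
Reactants: 9 propanal
Product: 10 pent-1-en-3-ol (racemic)
Conditions: CH2=CHMgBr, THF, 0 °C; 1 M HCl (aq.)
Reagents that add atoms: vinylmagnesium bromide, C=C[Mg]Br
Why: Grignard 1,2-addition of the vinyl nucleophile to the aldehyde; the racemic carbinol centre is destroyed in step 6.

**Step 6**
Reactants: 10 pent-1-en-3-ol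
Product: 11 pent-1-en-3-one (ethyl vinyl ketone)
Conditions: MnO2 (10 equiv), CH2Cl2, rt; filter, distil
Reagents that add atoms: none
Why: MnO2 oxidises the allylic alcohol selectively to the enone, giving fresh, inhibitor-free ethyl vinyl ketone for the radical step 12.

**Step 7**
Reactants: 8 methyl 3-(4,4-dimethoxy-1-methylpiperidin-3-yl)propanoate; 3 2-bromo-3-ethoxycyclopent-2-en-1-one
Product: 13 methyl 2-(2-bromo-3-oxocyclopent-1-en-1-yl)-3-(1-methyl-4-oxopiperidin-3-yl)propanoate (stereoisomer mixture), via alkoxide adduct 12 (not isolated)
Conditions: LiN(iPr)2 (commercial solution, 1.1 equiv), THF, −78 °C; 3, −78 → −30 °C; then 2 M HCl (aq.), THF, rt; NaHCO3 (aq.)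
Reagents that add atoms: water, O
Why: Stork–Danheiser alkylation, the ester enolate adding to the carbonyl of the vinylogous ester and aqueous acid then expelling ethanol with carbonyl transposition and cleaving the ketal; because the five-membered core is symmetrical a direct addition–elimination at the ethoxy carbon gives the same product, and both stereocentres (C15, C17) are epimerisable mixtures.

**Step 8**
Reactants: 13 methyl 2-(2-bromo-3-oxocyclopent-1-en-1-yl)-3-(1-methyl-4-oxopiperidin-3-yl)propanoate
Product: 14 methyl (1S)-1'-methyl-4',6-dioxo-3,4,5,6-tetrahydro-2H-spiro[pentalene-1,3'-piperidine]-3-carboxylate (17S spiro keto ester; C15 epimers)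
Conditions: Pd2(dba)3 (2.5 mol %), (R)-DTBM-SEGPHOS (6 mol %), PhOK (3 equiv), THF, 60 °C
Reagents that add atoms: none
Why: Proposed new method: enantioselective palladium-catalysed intramolecular α-alkenylation of a ketone by an α-bromo enone — zerovalent palladium inserts into the C13–Br bond, phenoxide generates the more substituted C17 enolate (the C9 enolate would need a seven-membered ring, and the acidic C15–H gives only an unproductive, reversibly formed dienolate), the enolate binds the divalent vinylpalladium as a six-membered palladacycle and C–C reductive elimination forges C17–C13, ring E and the quaternary spiro centre, the bisphosphine pocket choosing one enolate face under Curtin–Hammett conditions while the C15 epimers converge by base epimerisation; the closest known reactions are the racemic palladium-catalysed intramolecular α-alkenylation of ketones with vinyl halides and the enantioselective palladium-catalysed intramolecular α-arylation of aldehydes, ketones and amides that gives quaternary stereocentres.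

**Step 9**
Reactants: 14 17S spiro keto ester
Product: 15 methyl (1S)-1'-methyl-4'-oxo-6-(trifluoromethanesulfonyloxy)-4,5-dihydro-2H-spiro[pentalene-1,3'-piperidine]-3-carboxylate (17S dienyl triflate)
Conditions: NaH (1.05 equiv), THF, 0 °C; PhNTf2, 0 °C → rt
Reagents that add atoms: N-phenyl-bis(trifluoromethanesulfonimide), O=S(=O)(N(c1ccccc1)S(=O)(=O)C(F)(F)F)C(F)(F)F
Why: NaH removes the most acidic proton (C15–H of the vinylogous β-keto ester) and the extended enolate is O-sulfonylated by PhNTf2 (enol triflate formation), fixing the C12=C13–C14=C15 diene of the target inside rings E and F; C17 is untouched.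

**Step 10**
Reactants: 15 17S dienyl triflate; 16 potassium vinyltrifluoroborate
Product: 18 (9R,17S)-bridged keto ester (the target skeleton with C6 as a ketone bridge between C9 and C17 and without C7 and C1–C5), via trienoate 17 (not isolated)
Conditions: PdCl2(dppf) (5 mol %), Cs2CO3 (3 equiv), THF/H2O (9:1), 70 °C; then DBU (1 equiv), 70 °C
Reagents that add atoms: none
Why: Suzuki–Miyaura vinylation of the dienyl triflate gives a trienoate whose terminal carbon C10 is attacked by the C9 enolate of the ketone (its only enolisable position) in an intramolecular 1,8-conjugate (vinylogous Michael) addition that closes ring D; C9 is set because only the cis-bridged bicyclo[4.3.1] skeleton can form from 17S, and reprotonation returns the conjugated dienoate.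

**Step 11**
Reactants: 18 (9R,17S)-bridged keto ester
Product: 19 (9R,17S)-C6 spiro-epoxide (18 with C6=O replaced by a C6–O–C7H2 oxirane; both C6 epimers)
Conditions: Me3SI, KN(SiMe3)2, THF/DMSO, −10 °C → rt
Reagents that add atoms: trimethylsulfonium iodide, C[S+](C)C.[I-]
Why: Corey–Chaykovsky epoxidation, the small sulfonium methylide adding to the strained bridging ketone without touching the hindered dienoate; the C6 epimer ratio is irrelevant because C6 becomes a planar radical in step 12.

**Step 12**
Reactants: 19 (9R,17S)-C6 spiro-epoxide; 11 pent-1-en-3-one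
Product: 21 CNP0192143.3, the (3R,6R,9S,17R) hemiketal, via open hydroxy ketone 20 (not isolated)
Conditions: Cp2TiCl2 (20 mol %), Zn dust (3 equiv), 2,4,6-collidine·HCl (3.5 equiv), THF, rt, 11 (4 equiv) by syringe pump; NaHCO3 (aq.), silica gel
Reagents that add atoms: none
Why: Titanocene-catalysed reductive epoxide opening (Nugent–RajanBabu/Gansäuer conditions, trivalent titanium) gives the tertiary C6 radical, which should add to the enone (Giese addition) from the piperidine face because the other face is covered by C10–H and by C14/C15 of the pentalene hanging from sp2 C13, so the chain ends syn to the nitrogen bridge and C7–O syn to ring D (6R); the hydroxy ketone then closes to the thermodynamic hemiketal (3R).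

## Compound list

1 | cyclopentane-1,3-dione | O=C1CCC(=O)C1 | starting material
2 | 3-ethoxycyclopent-2-en-1-one | CCOC1=CC(=O)CC1 | intermediate
3 | 2-bromo-3-ethoxycyclopent-2-en-1-one | CCOC1=C(Br)C(=O)CC1 | intermediate
4 | 1-methylpiperidin-4-one | CN1CCC(=O)CC1 | starting material
5 | methyl acrylate | C=CC(=O)OC | starting material
6 | 1-methyl-4-(pyrrolidin-1-yl)-1,2,3,6-tetrahydropyridine | CN1CCC(=CC1)N1CCCC1 | intermediate (not isolated)
7 | methyl 3-(1-methyl-4-oxopiperidin-3-yl)propanoate, racemic | CN1CCC(=O)C(C1)CCC(=O)OC | intermediate
8 | methyl 3-(4,4-dimethoxy-1-methylpiperidin-3-yl)propanoate, racemic | CN1CCC(OC)(OC)C(C1)CCC(=O)OC | intermediate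
9 | propanal | CCC=O | starting material
10 | pent-1-en-3-ol, racemic | CCC(O)C=C | intermediate
11 | pent-1-en-3-one (ethyl vinyl ketone) | CCC(=O)C=C | intermediate
12 | methyl 2-(2-bromo-3-ethoxy-1-hydroxycyclopent-2-en-1-yl)-3-(4,4-dimethoxy-1-methylpiperidin-3-yl)propanoate, lithium alkoxide in the flask, stereoisomer mixture | CCOC1=C(Br)C(O)(CC1)C(CC1CN(C)CCC1(OC)OC)C(=O)OC | intermediate (not isolated)
13 | methyl 2-(2-bromo-3-oxocyclopent-1-en-1-yl)-3-(1-methyl-4-oxopiperidin-3-yl)propanoate, stereoisomer mixture | CN1CCC(=O)C(C1)CC(C(=O)OC)C1=C(Br)C(=O)CC1 | intermediate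
14 | methyl (1S)-1'-methyl-4',6-dioxo-3,4,5,6-tetrahydro-2H-spiro[pentalene-1,3'-piperidine]-3-carboxylate (17S; C15 epimers; C13=C14 enone) | CN1CCC(=O)[C@@]2(C1)CC(C(=O)OC)C1=C2C(=O)CC1 | intermediate
15 | methyl (1S)-1'-methyl-4'-oxo-6-(trifluoromethanesulfonyloxy)-4,5-dihydro-2H-spiro[pentalene-1,3'-piperidine]-3-carboxylate (17S) | CN1CCC(=O)[C@@]2(C1)CC(C(=O)OC)=C1C2=C(OS(=O)(=O)C(F)(F)F)CC1 | intermediate
16 | potassium vinyltrifluoroborate | [K+].C=C[B-](F)(F)F | starting material
17 | methyl (1S)-6-ethenyl-1'-methyl-4'-oxo-4,5-dihydro-2H-spiro[pentalene-1,3'-piperidine]-3-carboxylate (17S trienoate) | CN1CCC(=O)[C@@]2(C1)CC(C(=O)OC)=C1C2=C(C=C)CC1 | intermediate (not isolated)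
18 | (9R,17S)-bridged keto ester: N-methyl-3-azabicyclo[4.3.1]decan-10-one (C6 = carbonyl bridge, C9 and C17 bridgeheads) fused to the tetrahydropentalene dienoate | O=C2[C@@H]1CCC3=C4C(=C(C(=O)OC)C[C@@]42CN(C)C1)CC3 | intermediate
19 | (9R,17S)-C6 spiro-epoxide of 18 (C6 epimer mixture) | C5OC52[C@@H]1CCC3=C4C(=C(C(=O)OC)C[C@@]42CN(C)C1)CC3 | intermediate
20 | (6R,9S,17R)-6-(hydroxymethyl)-6-(3-oxopentyl) tetracycle, open form of the target | CCC(=O)CC[C@@]2(CO)[C@@H]1CCC3=C4C(=C(C(=O)OC)C[C@@]42CN(C)C1)CC3 | intermediate (not isolated)
21 | CNP0192143.3, (3R,6R,9S,17R) | CC[C@]1(O)CC[C@@]2(CO1)[C@@H]1CCC3=C4C(=C(C(=O)OC)C[C@@]42CN(C)C1)CC3 | target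

## Step count and risks

Total steps: 12. Longest linear sequence: 8 (steps 1, 2, 7, 8, 9, 10, 11, 12; equally 3, 4, 7–12), which is two thirds of the total. Steps 5 and 6 form a third branch that joins at the last step.

The three steps most likely to fail:

**Step 8 (the proposed new step).** Risks are slow oxidative addition or coupling because the substrate is partly present as its C15 dienolate, and insufficient enantioselectivity. The fallback sets out from 13 and comes back at 15. Compound 13 is cyclised with achiral Pd(PPh3)4 and PhOK in THF at reflux, the established racemic ketone α-alkenylation, to the racemic spiro keto ester F1. NaH and PhNTf2 convert it into the racemic dienyl triflate F2, which now has a single stereocentre. F2 is resolved by crystallising its salt with O,O'-di-p-toluoyltartaric acid from ethanol/ethyl acetate (the enantiomer of the acid is chosen so that the required salt crystallises), giving the tartrate salt F3 of the 17S triflate. Aqueous NaHCO3 liberates 15.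

**Step 10.** The trienoate is a weak acceptor and the 1,8-addition may stall or give side reactions under the basic coupling conditions. The fallback sets out from 15 and comes back at 18, and closes ring D through the C11–C12 bond instead. The C9 enolate of 15 (KN(SiMe3)2, THF, −78 °C) is added to phenyl vinyl sulfoxide to give the sulfoxide adduct F4. Heating in toluene at 110 °C over NaHCO3 eliminates the sulfoxide and gives the C9-vinyl ketone F5. Hydroboration of the vinyl group with 9-BBN gives the alkylborane F6, which is not isolated. Intramolecular B-alkyl Suzuki–Miyaura coupling with the C12 triflate (PdCl2(dppf), AsPh3, Cs2CO3, DMF/THF/H2O, 50 °C) gives 18. The base epimerises C9, so both C9 epimers funnel into the cis-bridged product.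

**Step 12.** Ethyl vinyl ketone may be reduced or polymerised by trivalent titanium, and the facial selectivity at C6 rests on a conformational argument that has to be confirmed by NOE. The fallback sets out from 19 and comes back at 21. The same titanocene-catalysed epoxide opening is run with N-methoxy-N-methylacrylamide, an acceptor class that is established for this reaction, to give the hydroxy Weinreb amide F7. EtMgBr (3 equiv, THF, −20 °C) then converts the Weinreb amide, in preference to the hindered conjugated ester, into the ethyl ketone, which closes to 21 on work-up. This fallback addresses the enone compatibility only, not the facial selectivity.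

## Further compounds

F1 | step 8 | methyl 1'-methyl-4',6-dioxo-3,4,5,6-tetrahydro-2H-spiro[pentalene-1,3'-piperidine]-3-carboxylate, racemic, C15 epimers | CN1CCC(=O)C2(C1)CC(C(=O)OC)C1=C2C(=O)CC1
F2 | step 8 | methyl 1'-methyl-4'-oxo-6-(trifluoromethanesulfonyloxy)-4,5-dihydro-2H-spiro[pentalene-1,3'-piperidine]-3-carboxylate, racemic | CN1CCC(=O)C2(C1)CC(C(=O)OC)=C1C2=C(OS(=O)(=O)C(F)(F)F)CC1
F3 | step 8 | O,O'-di-p-toluoyltartrate salt of the 17S dienyl triflate (one enantiomer of the acid; its configuration is not encoded in the SMILES) | CN1CCC(=O)[C@@]2(C1)CC(C(=O)OC)=C1C2=C(OS(=O)(=O)C(F)(F)F)CC1.OC(=O)C(OC(=O)c1ccc(C)cc1)C(OC(=O)c1ccc(C)cc1)C(O)=O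
F4 | step 10 | 17S dienyl triflate carrying a 2-(phenylsulfinyl)ethyl group at C9, epimer mixture | CN1CC(CCS(=O)c3ccccc3)C(=O)[C@@]2(C1)CC(C(=O)OC)=C1C2=C(OS(=O)(=O)C(F)(F)F)CC1
F5 | step 10 | 17S dienyl triflate carrying a vinyl group at C9, C9 epimers | CN1CC(C=C)C(=O)[C@@]2(C1)CC(C(=O)OC)=C1C2=C(OS(=O)(=O)C(F)(F)F)CC1
F6 | step 10 | 17S dienyl triflate carrying a 2-(9-borabicyclo[3.3.1]nonan-9-yl)ethyl group at C9 | CN1CC(CCB3C4CCCC3CCC4)C(=O)[C@@]2(C1)CC(C(=O)OC)=C1C2=C(OS(=O)(=O)C(F)(F)F)CC1
F7 | step 12 | (6R,9S,17R)-6-(hydroxymethyl)-6-[3-(methoxy(methyl)amino)-3-oxopropyl] tetracycle (hydroxy Weinreb amide) | CON(C)C(=O)CC[C@@]2(CO)[C@@H]1CCC3=C4C(=C(C(=O)OC)C[C@@]42CN(C)C1)CC3
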